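**Retrosynthetic overview**

1. Benzofuran locants are used; ring A is the carbocycle C3a/C4/C5/C6/C7/C7a and ring B the dihydrofuran O1/C2/C3/C3a/C7a. The strategy rests on O1 at C7a lying β to the C6 carbonyl through C7=C7a, so ring B is the intramolecular 1,4-adduct of the C2 hydroxyl to a 4-alkyl-o-quinone whose carbonyl carbons are C5 and C6.
2. Target 20 (2S,3S,5S) ⇒ O-methylation of o-quinol 19 ⇒ allylboration at C5 (the carbonyl not conjugated to O1) of bicyclic o-quinone 17.
3. 17 ⇒ O1–C7a disconnection (anodic oxidation, closes ring B) ⇒ catechol alcohol 14.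
4. 14 ⇒ C2–C3 bond by Evans syn-aldol of arylacetyl imide 6 with aldehyde 7, which sets C2 and C3; the imide carbonyl is then taken down to the C3 methyl.
5. Ring order: ring A is the catechol ring of 1 throughout, ring B closes in step 8, and C5 is set last.

Key step: step 8

Assumption: the sense of induction of the 3,3'-dibromo-BINOL catalyst on the C5 carbonyl of 17 cannot be assigned in advance. A trial settles which catalyst enantiomer is the one giving the 5S epimer. The C5 epimers are diastereomers and separable by chromatography.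

**Route**

Step 1
Reactants: 1 3,4-dihydroxyphenylacetic acid
Product: 3 2-[3,4-bis(tert-butyldimethylsilyloxy)phenyl]acetic acid, via tris-silylated silyl ester 2 (not isolated)
Conditions: TBSCl (3.3 equiv), imidazole, DMF, rt; then AcOH/THF/H2O, rt
Reagents that add atoms: tert-butyldimethylsilyl chloride, CC(C)(C)[Si](C)(C)Cl
Why: Corey silylation covers both phenols and the acid, and the silyl ester is far more labile than the aryl silyl ethers, so mild aqueous acid should hydrolyse it alone.

Step 2
Reactants: 3 2-[3,4-bis(tert-butyldimethylsilyloxy)phenyl]acetic acid; 4 (S)-4-benzyl-2-oxazolidinone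
Product: 6 (S)-4-benzyl-3-{2-[3,4-bis(tert-butyldimethylsilyloxy)phenyl]acetyl}oxazolidin-2-one, via mixed pivalic anhydride 5 (not isolated)
Conditions: PivCl, Et3N, THF, −20 °C; then 4, LiCl, −20 °C to rt
Reagents that add atoms: none
Why: N-acylation of the oxazolidinone through a mixed anhydride (LiCl/Et3N variant); the nucleophile should attack the unhindered arylacetyl carbonyl of 5, not the pivaloyl one.

Step 3
Reactants: 6 (S)-4-benzyl-3-{2-[3,4-bis(tert-butyldimethylsilyloxy)phenyl]acetyl}oxazolidin-2-one; 7 3,4,5-trimethoxybenzaldehyde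
Product: 10 (S)-4-benzyl-3-[(2S,3S)-2-[3,4-bis(tert-butyldimethylsilyloxy)phenyl]-3-hydroxy-3-(3,4,5-trimethoxyphenyl)propanoyl]oxazolidin-2-one, via Z-dibutylboron enolate 8 (not isolated), via dibutylboron aldolate 9 (not isolated)
Conditions: Bu2BOTf, iPr2NEt, CH2Cl2, −78 to 0 °C; then 7, −78 to 0 °C; pH 7 buffer, MeOH, H2O2, 0 °C
Reagents that add atoms: none
Why: Evans syn-aldol: the Z-boron enolate 8 should add to 7 through a Zimmerman–Traxler chair on the enolate face away from the benzyl group of the dipole-opposed auxiliary, setting the future C3 and C2 as 2S,3S (aryl and hydroxyl syn, which becomes trans on ring B).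

Step 4
Reactants: 10 the aldol adduct
Product: 11 (1S,2R)-2-[3,4-bis(tert-butyldimethylsilyloxy)phenyl]-1-(3,4,5-trimethoxyphenyl)propane-1,3-diol
Conditions: LiBH4, MeOH (1 equiv), THF, 0 °C
Reagents that add atoms: none
Why: Reductive cleavage of the imide by LiBH4 should give the primary alcohol and release the auxiliary without touching the aryl silyl ethers or either stereocentre (the descriptor changes by priority only).

Step 5
Reactants: 11 the 1,3-diol
Product: 12 (2R,3S)-2-[3,4-bis(tert-butyldimethylsilyloxy)phenyl]-3-hydroxy-3-(3,4,5-trimethoxyphenyl)propyl 4-methylbenzenesulfonate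
Conditions: TsCl (1.1 equiv), pyridine, CH2Cl2, 0 °C; used at once
Reagents that add atoms: 4-toluenesulfonyl chloride, Cc1ccc(cc1)S(=O)(=O)Cl
Why: Selective sulfonylation: the primary hydroxyl should react well ahead of the hindered secondary benzylic one at 0 °C.

Step 6
Reactants: 12 the primary tosylate
Product: 13 (1S,2S)-2-[3,4-bis(tert-butyldimethylsilyloxy)phenyl]-1-(3,4,5-trimethoxyphenyl)propan-1-ol
Conditions: LiBHEt3 (3.5 equiv), THF, 0 °C to rt; NH4Cl work-up
Reagents that add atoms: none
Why: SN2 displacement of the primary tosylate by hydride (superhydride reduction) should turn CH2OTs into the C3 methyl faster than the neighbouring alkoxide can close an oxetane, with no bond to a stereocentre broken.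

Step 7
Reactants: 13 the bis-silyl ether
Product: 14 (1S,2S)-2-(3,4-dihydroxyphenyl)-1-(3,4,5-trimethoxyphenyl)propan-1-ol
Conditions: KHF2, MeOH, rt, argon
Reagents that add atoms: none
Why: Fluoride desilylation with KHF2 is selective for aryl silyl ethers and weakly acidic, so the catechol should be freed without air oxidation and without disturbing the benzylic alcohol.

Step 8
Reactants: 14 (1S,2S)-2-(3,4-dihydroxyphenyl)-1-(3,4,5-trimethoxyphenyl)propan-1-ol
Product: 17 (2S,3S)-3-methyl-2-(3,4,5-trimethoxyphenyl)-2,3-dihydrobenzofuran-5,6-dione, via open-chain o-quinone 15 (not isolated), via bicyclic catechol 16 (not isolated)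
Conditions: graphite anode, Pt-wire cathode, undivided cell, LiClO4 (0.1 M), MeCN/HFIP (4:1), anode held at the first oxidation wave of 14 (read from a voltammogram, expected near +1.0 V vs Ag/AgCl), about 4 F/mol, 0 °C, argon; product kept cold and free of base
Reagents that add atoms: none
Why: Two-electron oxidation of the catechol gives o-quinone 15, in which the ring carbon ortho to the side chain (the future C7a) is the β-carbon of an enone; the C2 hydroxyl adds there, tautomerisation gives catechol 16, and 16, being more electron-rich than 14, is oxidised at the same potential to 17 (an ECE sequence). The closest known reaction type is the anodic alkoxylation of 4-alkylcatechols in alcohols, which gives 4-alkoxy-5-alkyl-o-benzoquinones by the same addition ortho to the alkyl group; here it is intramolecular, as in the cyclisation of dopaquinone. Ring B closes in the 5-exo-trig mode, the attacked C7a=C7 bond lying outside the new ring. No stereocentre is created: the C2–O and C3–H bonds stay intact, so the 2S,3S (trans) configuration from the aldol is carried over, and trans is also the more stable arrangement should C2 ever ionise reversibly. The step needs oxygen capture at C7a to outrun tautomerisation of 15 to a quinone methide through the C3 hydrogen, and needs the trimethoxyphenyl ring to stay unoxidised. The easy five-membered closure, the base-free hydrogen-bond-donating medium and a potential held well below the trimethoxyarene wave should secure both.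

Step 9
Reactants: 17 (2S,3S)-3-methyl-2-(3,4,5-trimethoxyphenyl)-2,3-dihydrobenzofuran-5,6-dione
Product: 19 (2S,3S,5S)-5-allyl-5-hydroxy-3-methyl-2-(3,4,5-trimethoxyphenyl)-2,3-dihydrobenzofuran-6(5H)-one, via diisopropyl borate ester 18 (not isolated)
Conditions: allylB(OiPr)2 (1.5 equiv), 3,3'-Br2-BINOL (15 mol%, used as whichever enantiomer delivers 5S), PhMe/PhCF3 (3:1), −35 °C; pH 7 buffer; chromatography to remove any C5 epimer
Reagents that add atoms: allyldiisopropoxyborane, C=CCB(OC(C)C)OC(C)C
Why: Proposed new method: diol-catalysed allylboration is established for aryl and alkenyl ketones but not for an o-quinone carbonyl; the BINOL-bound allylboronate formed by isopropoxy exchange should deliver allyl through a closed chair transition state to C5 (the more electrophilic carbonyl, since C6 is deactivated as a vinylogous ester by O1), and the catalyst, not the remote C2/C3 centres, should direct it to the Re face of C5, syn to the C3 methyl, to set 5S; the closest known reaction types are the BINOL-catalysed asymmetric allylboration of ketones and the uncatalysed 1,2-allylation of o-quinones by allylmetal reagents.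

Step 10
Reactants: 19 (2S,3S,5S)-5-allyl-5-hydroxy-3-methyl-2-(3,4,5-trimethoxyphenyl)-2,3-dihydrobenzofuran-6(5H)-one
Product: 20 (2S,3S,5S)-5-allyl-5-methoxy-3-methyl-2-(3,4,5-trimethoxyphenyl)-2,3-dihydrobenzofuran-6(5H)-one
Conditions: MeI (excess), Ag2O, 4 Å MS, CH2Cl2, 35 °C, dark
Reagents that add atoms: iodomethane, CI
Why: Purdie methylation alkylates the neutral tertiary α-ketol oxygen without strong base or acid, which should avoid anionic oxy-Cope and α-ketol shifts of the 5-allyl-5-hydroxy dienone; the C5–O bond is not broken, so 5S is kept.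

**Compound list**

1 | 3,4-dihydroxyphenylacetic acid | OC(=O)Cc1ccc(O)c(O)c1 | starting material
2 | tert-butyldimethylsilyl 2-[3,4-bis(tert-butyldimethylsilyloxy)phenyl]acetate | CC(C)(C)[Si](C)(C)OC(=O)Cc1ccc(O[Si](C)(C)C(C)(C)C)c(O[Si](C)(C)C(C)(C)C)c1 | intermediate
3 | 2-[3,4-bis(tert-butyldimethylsilyloxy)phenyl]acetic acid | OC(=O)Cc1ccc(O[Si](C)(C)C(C)(C)C)c(O[Si](C)(C)C(C)(C)C)c1 | intermediate
4 | (S)-4-benzyl-2-oxazolidinone | O=C1N[C@@H](Cc2ccccc2)CO1 | starting material
5 | 2-[3,4-bis(tert-butyldimethylsilyloxy)phenyl]acetic pivalic anhydride | CC(C)(C)C(=O)OC(=O)Cc1ccc(O[Si](C)(C)C(C)(C)C)c(O[Si](C)(C)C(C)(C)C)c1 | intermediate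
6 | (S)-4-benzyl-3-{2-[3,4-bis(tert-butyldimethylsilyloxy)phenyl]acetyl}oxazolidin-2-one | O=C1N(C(=O)Cc2ccc(O[Si](C)(C)C(C)(C)C)c(O[Si](C)(C)C(C)(C)C)c2)[C@@H](Cc2ccccc2)CO1 | intermediate
7 | 3,4,5-trimethoxybenzaldehyde | COc1cc(C=O)cc(OC)c1OC | starting material
8 | Z-dibutylboron enolate of 6 | CCCCB(CCCC)O/C(=C\c1ccc(O[Si](C)(C)C(C)(C)C)c(O[Si](C)(C)C(C)(C)C)c1)N1[C@@H](Cc2ccccc2)COC1=O | intermediate
9 | dibutylboron aldolate of 10 | O=C1N(C(=O)[C@H]([C@H](OB(CCCC)CCCC)c2cc(OC)c(OC)c(OC)c2)c2ccc(O[Si](C)(C)C(C)(C)C)c(O[Si](C)(C)C(C)(C)C)c2)[C@@H](Cc2ccccc2)CO1 | intermediate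
10 | (S)-4-benzyl-3-[(2S,3S)-2-[3,4-bis(tert-butyldimethylsilyloxy)phenyl]-3-hydroxy-3-(3,4,5-trimethoxyphenyl)propanoyl]oxazolidin-2-one | O=C1N(C(=O)[C@H]([C@H](O)c2cc(OC)c(OC)c(OC)c2)c2ccc(O[Si](C)(C)C(C)(C)C)c(O[Si](C)(C)C(C)(C)C)c2)[C@@H](Cc2ccccc2)CO1 | intermediate
11 | (1S,2R)-2-[3,4-bis(tert-butyldimethylsilyloxy)phenyl]-1-(3,4,5-trimethoxyphenyl)propane-1,3-diol | OC[C@H]([C@H](O)c1cc(OC)c(OC)c(OC)c1)c1ccc(O[Si](C)(C)C(C)(C)C)c(O[Si](C)(C)C(C)(C)C)c1 | intermediate
12 | (2R,3S)-2-[3,4-bis(tert-butyldimethylsilyloxy)phenyl]-3-hydroxy-3-(3,4,5-trimethoxyphenyl)propyl 4-methylbenzenesulfonate | Cc1ccc(cc1)S(=O)(=O)OC[C@H]([C@H](O)c1cc(OC)c(OC)c(OC)c1)c1ccc(O[Si](C)(C)C(C)(C)C)c(O[Si](C)(C)C(C)(C)C)c1 | intermediate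
13 | (1S,2S)-2-[3,4-bis(tert-butyldimethylsilyloxy)phenyl]-1-(3,4,5-trimethoxyphenyl)propan-1-ol | C[C@H]([C@H](O)c1cc(OC)c(OC)c(OC)c1)c1ccc(O[Si](C)(C)C(C)(C)C)c(O[Si](C)(C)C(C)(C)C)c1 | intermediate
14 | (1S,2S)-2-(3,4-dihydroxyphenyl)-1-(3,4,5-trimethoxyphenyl)propan-1-ol | C[C@H]([C@H](O)c1cc(OC)c(OC)c(OC)c1)c1ccc(O)c(O)c1 | intermediate
15 | 4-[(1S,2S)-1-hydroxy-1-(3,4,5-trimethoxyphenyl)propan-2-yl]cyclohexa-3,5-diene-1,2-dione | C[C@H]([C@H](O)c1cc(OC)c(OC)c(OC)c1)C1=CC(=O)C(=O)C=C1 | intermediate
16 | (2S,3S)-3-methyl-2-(3,4,5-trimethoxyphenyl)-2,3-dihydrobenzofuran-5,6-diol | C[C@@H]1[C@@H](c2cc(OC)c(OC)c(OC)c2)Oc2cc(O)c(O)cc12 | intermediate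
17 | (2S,3S)-3-methyl-2-(3,4,5-trimethoxyphenyl)-2,3-dihydrobenzofuran-5,6-dione | C[C@@H]1[C@@H](c2cc(OC)c(OC)c(OC)c2)OC2=CC(=O)C(=O)C=C12 | intermediate
18 | diisopropyl borate ester of 19 | C=CC[C@]1(OB(OC(C)C)OC(C)C)C=C2C(=CC1=O)O[C@H](c1cc(OC)c(OC)c(OC)c1)[C@H]2C | intermediate
19 | (2S,3S,5S)-5-allyl-5-hydroxy-3-methyl-2-(3,4,5-trimethoxyphenyl)-2,3-dihydrobenzofuran-6(5H)-one | C=CC[C@]1(O)C=C2C(=CC1=O)O[C@H](c1cc(OC)c(OC)c(OC)c1)[C@H]2C | intermediate
20 | (2S,3S,5S)-5-allyl-5-methoxy-3-methyl-2-(3,4,5-trimethoxyphenyl)-2,3-dihydrobenzofuran-6(5H)-one | C=CC[C@]1(OC)C=C2C(=CC1=O)O[C@H](c1cc(OC)c(OC)c(OC)c1)[C@H]2C | target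

**Step count**

Total steps: 10. Longest linear sequence: 10 steps (from 1 to 20).

**Steps most likely to fail**

Step 9 (bears the label). The flat C5 carbonyl may be attacked with weak facial discrimination, because the resident centres are remote and uncatalysed addition may compete. The quinone may also be lost by tautomerisation through the C3 hydrogen, which would aromatise ring B. The fallback sets out from 17 and uses known chemistry: Barbier allylation with indium powder and allyl bromide in THF/DMF at 0 °C, the established 1,2-allylation of o-quinones and 1,2-diones by allylindium reagents. It should add at C5 without facial control and give 19 together with its C5 epimer, (2S,3S,5R)-5-allyl-5-hydroxy-3-methyl-2-(3,4,5-trimethoxyphenyl)-2,3-dihydrobenzofuran-6(5H)-one F1. The two diastereomers are separated by chromatography on silica (preparative HPLC if needed), and the route is rejoined at 19.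

Step 8. Ring closure may be outrun by tautomerisation of the open-chain quinone to a quinone methide or by its coupling with unreacted catechol, and a drifting potential may over-oxidise the trimethoxyphenyl ring. The fallback sets out from 14 and forms the O1–C7a bond by substitution instead of addition. Oxidation at a carbon anode in methanol containing NaOAc, the known intermolecular methoxylation of 4-alkylcatechols, should give 4-[(1S,2S)-1-hydroxy-1-(3,4,5-trimethoxyphenyl)propan-2-yl]-5-methoxycyclohexa-3,5-diene-1,2-dione F2. Catalytic camphorsulfonic acid in CH2Cl2 over 4 Å sieves should then let the C2 hydroxyl displace the methoxy group by addition–elimination at the vinylogous ester carbon, closing ring B and rejoining the route at 17.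

Step 10. Alkylation of the hindered tertiary hydroxyl may be slow, and during that time the o-quinol may dimerise by Diels–Alder reaction or shift its allyl group. The fallback sets out from 19 and alkylates a preformed alkoxide instead of the neutral alcohol. LiHMDS in THF at −78 °C should give the lithium alkoxide of 19 F3, which is quenched at −78 °C with MeOTf to give 20 directly. The lithium counter-ion and the low temperature should keep anionic oxy-Cope and α-ketol rearrangements slow.

**Further compounds**

F1 | step 9 | (2S,3S,5R)-5-allyl-5-hydroxy-3-methyl-2-(3,4,5-trimethoxyphenyl)-2,3-dihydrobenzofuran-6(5H)-one | C=CC[C@@]1(O)C=C2C(=CC1=O)O[C@H](c1cc(OC)c(OC)c(OC)c1)[C@H]2C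
F2 | step 8 | 4-[(1S,2S)-1-hydroxy-1-(3,4,5-trimethoxyphenyl)propan-2-yl]-5-methoxycyclohexa-3,5-diene-1,2-dione | C[C@H]([C@H](O)c1cc(OC)c(OC)c(OC)c1)C1=CC(=O)C(=O)C=C1OC
F3 | step 10 | lithium alkoxide of 19 | [Li+].C=CC[C@]1([O-])C=C2C(=CC1=O)O[C@H](c1cc(OC)c(OC)c(OC)c1)[C@H]2C
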